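The maple run cannot show me how fast the right-handed substrate goes: its lowest reading, 49.6% of the charge, lies 0.4 percentage points below its starting share, against a scatter of 0.3 points. So I looked for a rough estimate rather than a rate.

- maple: left-handed substrate 0.41 M; right-handed substrate 0.41 M; gas 71 mM (held); free catalyst 0.20 mM; the very flask that is asked about, followed so far
- flask: left-handed substrate 0.41 M; gas 71 mM (held); free catalyst 0.20 mM; right-handed substrate 0.41 M; time 4.0 h

- maple (time / min: right-handed substrate / %, left-handed substrate / %): 4.00: 49.9, 48.3; 8.00: 50.1, 46.0; 12.0: 50.1, 44.3; 15.0: 50.3, 43.0; 20.0: 50.3, 40.7; 25.0: 50.0, 37.4; 30.0: 49.6, 35.2

(scatter of a reading: 0.3 percentage points)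

* whether the excess of right-handed substrate over left-handed substrate among what is left of the two reaches 98% by 4.0 h (no / yes)
* the highest excess of right-handed substrate over left-handed substrate among what is left of the two up to 4.0 h

- free catalyst is single-handed; left-handed substrate and right-handed substrate are mirror images of each other, charged as a racemate, each of them at the stated concentration
- the numbers in the tables scatter by 0.3 percentage points (one standard deviation)
- at the start none of the gas is in solution

I took that lowest reading at face value as the right-handed loss and divided the logarithm of the left-handed loss at 30.0 min by the logarithm of that loss, which gave 43.7. This selectivity factor, the ratio of the two specific rates with time divided out, is a rough reading. The wanted excess of 98% means the left-handed substrate stands at 0.0101 of the right-handed, so on that reading the right-handed substrate keeps 89.8% of its own charge.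

The pace was the other question. The left-handed substrate fell in a straight line from 48.3% to 35.2% of the charge, and its clearance time, its charged share divided by that pace 1.65 h, came out as the figure just printed. The 4.0 h allowed is longer by a factor of 2.42, so that is the slowing, on average, that I could accept. I expected the excess to be reached.

The forecast worked from a selectivity of 30 rather than my 43.7. It said yes, with a top of 99.8%, since “the excess keeps climbing towards 100 %”.

The flask gave yes and a top of >99.9%, reaching the wanted excess at 2.51 h.

    reagent + free catalyst + left-handed substrate → free catalyst + left-handed product (k = 10400 /M²/min)
    reagent + free catalyst + right-handed substrate → free catalyst + right-handed product (k = 84.9 /M²/min)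
    2 reagent → self-condensation product (k = 0.0655 /M/min)
    2 free catalyst → spent catalyst (k = 12.5 /M/min)
    gas ⇌ reagent, rate k5*(csat - [reagent]) (kL = 0.0665 /min)

Measured against my clearance time, the flask took longer by a factor of 1.52 to reach the wanted excess, less than the 2.42 I had allowed. The part of the charge reacted, said of that value alone, depends on the hour of the reading: the same run stands at 54.0% at 4.00 h and, read ten times later, at 68.4%.

The data are simulated on assumed constants, and the scatter is random.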